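(The constants used here are made up; the flask was simulated.)

The nucleophile charge for this flask is to be set by counting what the mark costs.

electrophile 0.10 M; time 15 min

* the concentration of nucleophile at which the part of the electrophile that has reacted at 15 min is just 50%, in M

1. At the start the flask holds electrophile and nucleophile. Electrophile and dormant form relax to balance with a half-life of 0.694 min, far shorter than the 15 min run, so the dormant form then stands at 0.22 times the electrophile.
2. Each turnover takes one nucleophile into product, and this reckoning lets the acid set free take a second as protonated nucleophile, because the constant 9600 M⁻¹ far exceeds the 81 M⁻¹ and 70 M⁻¹ of the idle adducts.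
3. The time 1.75 min, one over the rate constant of step 1 times the electrophile charge, is shorter than the run, so this reckoning takes the charge of nucleophile, here the limiting reagent, to be turned over by the time asked.
4. This reckoning counts the dormant form as electrophile used. At the mark, electrophile stands at 0.0500 M and dormant form at 0.0110 M, which leaves 0.0390 M of product, idle adduct B counted in, to be made.
5. The nucleophile price of the mark, twice the product the mark requires, comes to 0.0780 M; this count leaves out free nucleophile, free acid set free and the adducts.
6. The price stands for nucleophile that is there from the start, and none is to be added during the run.

The forecast gives 0.104 M, within 0.1 M to 0.11 M, which is more than this reckoning; its ground is that “reaching 50% conversion (0.05 M) consumes about 0.10 M”.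

The simulation gives 0.0774 M.

    electrophile + nucleophile → acid set free + product (k1 = 5.7 M⁻¹ min⁻¹)
    nucleophile + acid set free ⇌ protonated nucleophile, settled at all times (K2 = 9600 M⁻¹)
    nucleophile + acid set free ⇌ idle adduct A, settled at all times (K3 = 81 M⁻¹)
    electrophile ⇌ dormant form (K4 = 0.22, k4 = 0.18 min⁻¹)
    nucleophile + product ⇌ idle adduct B, settled at all times (K5 = 70 M⁻¹)

At 15.0 min, 1.22% of the nucleophile charged to this flask is still free. A second flask, charged with a quarter more nucleophile, holds 0.0968 M; at the same price this buys 0.0484 M of product, so the electrophile used is reckoned at 57.7%, and the simulation of that second flask reads 56.8% at 15 min.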